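The numbers of this flask were chosen freely; the run is a simulation.

1. At early times substrate takes up partner to give first product, and the loss step, in which first product takes up partner to give double product, has little to work on. The flasks and the questions:

the same everywhere: substrate 0.050 M; gas 2.5 mM (held); time 3.0 min

| flask | temperature |
|---|---|
| elm | −10 °C |
| birch | 20 °C |
| ash | 5 °C |
| oak | 35 °C |

* the flask that comes out highest in amount of first product, in percent of the substrate charged, or "all alike" when all lie within 1.5 percentage points (elm / birch / ash / oak / all alike)
* first product at the end, in percent of the substrate charged, elm
* first product at the end, in percent of the substrate charged, birch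
* first product at the end, in percent of the substrate charged, ash
* first product at the end, in percent of the substrate charged, oak

- what is said of first product includes crystals
- crystals is a solid; its amount is given per volume of the solution
- at the start none of partner is dissolved
- the list of constants is for 35 °C, to be carried to other temperatures by the activation energies

    partner + first product → double product (k1 = 18 /M/s, Ea1 = 56.0 kJ/mol)
    gas ⇌ partner, rate k2*(csat - [partner]) (k2 = 1.6 /s, csat = 2.5 mM)
    crystals ⇌ first product, rate k3*(cs3 - [first product]) while solid is left; crystals form when [first product] > cs3 (cs3 = 11 mM, k3 = 1.9 /s)
    substrate + partner → first product (k4 = 18 /M/s, Ea4 = 41.0 kJ/mol)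
    (constants at 35 °C)

2. Two things then freeze in this reckoning of mine. Partner is taken as sitting at saturation, 2.5 mM. Dissolved first product stops at its solubility, 22.0% of the charge, while crystals stand.

3. Two rates remain, as fractions of the charge. Making goes with the substrate fraction left, and losing goes with that frozen fraction. Partner stands in both, so it cancels from their ratio. They balance at the break-even fraction of substrate, which is the selectivity factor (loss constant over making constant) times the frozen fraction: 22.0% in oak, 11.7% in ash. Above it first product climbs; below it, while crystals last, first product falls.

4. With partner frozen, substrate decays pseudo-first-order. Ash runs 1.44 substrate lifetimes in 3.0 min, which leaves 23.6%, still above break-even. Subtracting the steady loss gives 59.5% for ash, 36.6% for elm and 39.0% for birch. In oak the steady loss would reach 178% of the charge, so oak is reckoned empty of first product. My pick is ash.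

5. The forecast also names ash, because “ash gives the best balance”: elm 36.7%, birch 46.5%, ash 59.8%, oak 1.1%. My birch is lower.

6. The simulation gives ash: elm 36.7%, birch 45.7%, ash 59.6%, oak 1.06%.

Ash ends with substrate at 26%, above its break-even, and crystals at 37.6%. In oak at 0.687 min, the making step uses partner 1.3 times as fast as the loss step, which by the break-even fraction, with dissolved first product at its solubility, corresponds to substrate near 27.6%.

7. Take oak read at 50 s. Frozen partner gives substrate 10.5%, under 22.0%, so first product should be past its turning. The computed flask holds substrate 20%, still under break-even, with first product 47.1%, and oak read at 80 s shows less, 36.2%.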